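**Strategy.** Everything rests on disconnecting the C10–O bond of the 3(2H)-furanone that bridges the ten-membered carbocycle (germacrane numbering). The key step turns a monocyclic precursor, the macrocyclic (1S,10S)-1,10-epoxy-4Z-en-3-ol 27, into the bridged furanone in one operation: oxidation to the β,γ-epoxy enone, transannular attack of the C3 carbonyl oxygen on C10 with inversion (setting the quaternary centre), and oxidation of the liberated C1 alcohol. It exploits the 1,3-relationship of the C3 carbonyl and the C1–C10 epoxide within the five-membered ring O–C3–C2–C1–C10. The precursor comes from an auxiliary-controlled aldol lactonisation, reagent-controlled reduction and epoxidation, and a chromium-mediated ring closure at C3–C4.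

Key step: step 17

Remark: germacrane numbering is used for skeleton atoms (ring C1–C10, lactone C11–C13, C14 on C10, C15 on C4); the L-fructose-derived Shi ketone is taken as commercially available; a centre left undefined in a SMILES string (C3 in 27, F1, F2, F4; lactone C3 in 21, 22) denotes an inconsequential epimer mixture.

**Step 1**
Reactants: 1 4-(tert-butyldimethylsilyloxy)but-1-yne; 2 ethylene oxide
Product: 5 (E)-6-(tert-butyldimethylsilyloxy)-4-methylhex-3-en-1-ol, via alkenyldimethylalane 3 (not isolated), via lithium alkenylalanate 4 (not isolated)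
Conditions: AlMe3, Cp2ZrCl2 (cat.), CH2Cl2, 0 °C to rt; n-BuLi, THF, −78 °C; then 2, −78 °C to rt; aq. Rochelle salt
Reagents that add atoms: trimethylaluminium, C[Al](C)C
Why: Negishi carboalumination adds Me and Al syn across the terminal alkyne with Me on the internal carbon, and the derived alanate opens ethylene oxide with retention of geometry, so the E-trisubstituted C1=C10 alkene and the C2–C3 unit should form in one pot.

**Step 2**
Reactants: 5 (E)-6-(tert-butyldimethylsilyloxy)-4-methylhex-3-en-1-ol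
Product: 6 PMB ether of 5
Conditions: NaH, 4-methoxybenzyl chloride, Bu4NI (cat.), THF/DMF, 0 °C to rt
Reagents that add atoms: 4-methoxybenzyl chloride, COc1ccc(CCl)cc1
Why: Williamson etherification of the primary alkoxide installs a PMB group that is orthogonal to the silyl ethers used later and is removable by oxidation.

**Step 3**
Reactants: 6 PMB ether of 5
Product: 7 (E)-6-(4-methoxybenzyloxy)-3-methylhex-3-en-1-ol
Conditions: CSA (cat.), MeOH, 0 °C
Reagents that add atoms: none
Why: Acid-catalysed methanolysis removes the primary TBS ether while the PMB ether and the trisubstituted alkene should be untouched.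

**Step 4**
Reactants: 7 (E)-6-(4-methoxybenzyloxy)-3-methylhex-3-en-1-ol
Product: 8 (E)-6-(4-methoxybenzyloxy)-3-methylhex-3-enal
Conditions: DMP, pyridine, CH2Cl2, 0 °C to rt; used crude
Reagents that add atoms: none
Why: Buffered Dess–Martin oxidation gives the β,γ-unsaturated aldehyde under non-basic conditions, which should prevent migration of the alkene into conjugation.

**Step 5**
Reactants: 9 (R)-4-benzyloxazolidin-2-one; 10 methyl 4-chloro-4-oxobutanoate
Product: 11 methyl 4-[(R)-4-benzyl-2-oxooxazolidin-3-yl]-4-oxobutanoate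
Conditions: n-BuLi, THF, −78 °C; then 10, −78 to 0 °C
Reagents that add atoms: none
Why: N-acylation of the lithiated oxazolidinone by the succinic half-ester chloride gives the aldol donor.

**Step 6**
Reactants: 8 (E)-6-(4-methoxybenzyloxy)-3-methylhex-3-enal; 11 methyl 4-[(R)-4-benzyl-2-oxooxazolidin-3-yl]-4-oxobutanoate
Product: 13 trans-lactone imide (C7 R and C8 S), via syn-aldol adduct 12 (not isolated)
Conditions: 11, Bu2BOTf, iPr2NEt, CH2Cl2, 0 °C; then 8, −78 to 0 °C; pH 7 buffer, MeOH, H2O2; then CSA (cat.), CH2Cl2, rt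
Reagents that add atoms: none
Why: The Evans syn-aldol reaction of the Z-boron enolate sets C7 and C8 under control of the (R)-auxiliary, and the syn adduct lactonises onto the methyl ester to the trans-4,5-disubstituted γ-lactone.

**Step 7**
Reactants: 13 trans-lactone imide
Product: 14 (2S,3R)-2-[(E)-5-(4-methoxybenzyloxy)-2-methylpent-2-en-1-yl]-5-oxooxolane-3-carboxylic acid
Conditions: LiOH, H2O2, THF/H2O, 0 °C; Na2SO3; then 1 M HCl
Reagents that add atoms: hydrogen peroxide, OO
Why: Lithium hydroperoxide cleaves the exocyclic imide carbonyl selectively, and acidification re-closes any opened γ-lactone, the only ring size available to the C8 hydroxyl.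

**Step 8**
Reactants: 14 lactone acid; 15 tributyl(prop-1-yn-1-yl)stannane
Product: 17 (4R,5S)-4-(but-2-ynoyl)-5-[(E)-5-(4-methoxybenzyloxy)-2-methylpent-2-en-1-yl]oxolan-2-one, via acid chloride 16 (not isolated)
Conditions: (COCl)2, DMF (cat.), CH2Cl2, 0 °C to rt; evaporate; then 15, PdCl2(PPh3)2 (cat.), 1,2-dichloroethane, 60 °C
Reagents that add atoms: none
Why: Stille acylation of the acid chloride with the alkynylstannane forms the ynone under neutral conditions that should leave the lactone and the epimerisable C7 centre intact.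

**Step 9**
Reactants: 17 ynone
Product: 18 (4R,5S)-4-[(Z)-3-iodobut-2-enoyl] lactone
Conditions: NaI, AcOH, rt
Reagents that add atoms: sodium iodide, [Na+].[I-]
Why: Conjugate hydroiodination of the ynone proceeds by anti addition under kinetic control to the (Z)-β-iodo enone, which fixes the later 4Z geometry with iodine cis to C6.

**Step 10**
Reactants: 18 (Z)-β-iodo enone
Product: 19 (4S,5S)-4-[(1R,2Z)-1-hydroxy-3-iodobut-2-en-1-yl] lactone
Conditions: (S)-2-methyl-CBS-oxazaborolidine, catecholborane, toluene, −78 °C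
Reagents that add atoms: none
Why: Corey–Bakshi–Shibata reduction with the iodoalkenyl group acting as the large substituent should deliver hydride to the face that gives the C6 configuration of the target, and catecholborane leaves the lactone and the isolated alkene alone.

**Step 11**
Reactants: 19 allylic alcohol
Product: 20 C6 TBS ether of 19
Conditions: TBSOTf, 2,6-lutidine, CH2Cl2, −78 to 0 °C
Reagents that add atoms: tert-butyldimethylsilyl triflate, CC(C)(C)[Si](C)(C)OS(=O)(=O)C(F)(F)F
Why: Silylation masks the C6 hydroxyl before enolate chemistry and the later oxidations, and prevents base-induced translactonisation to the 6,12-olide.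

**Step 12**
Reactants: 20 C6 TBS ether
Product: 23 α-methylene lactone, via Mannich base 21 (not isolated), via ammonium iodide 22 (not isolated)
Conditions: LDA, THF, −78 °C; Eschenmoser's salt, −78 to 0 °C; then MeI, CH2Cl2/MeOH, rt; evaporate; then aq. NaHCO3, CH2Cl2, rt
Reagents that add atoms: Eschenmoser's salt (N,N-dimethylmethyleneiminium iodide), C=[N+](C)C.[I-]
Why: Mannich reaction of the kinetic lactone enolate, N-quaternisation and elimination of trimethylamine is the standard Eschenmoser α-methylenation of γ-lactones.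

**Step 13**
Reactants: 23 α-methylene lactone
Product: 24 primary alcohol at C3
Conditions: DDQ, CH2Cl2/pH 7 buffer, 0 °C
Reagents that add atoms: none
Why: Oxidative cleavage of the PMB ether is selective for the electron-rich benzyl group and should spare the silyl ether, the vinyl iodide and both alkenes.

**Step 14**
Reactants: 24 homoallylic alcohol
Product: 25 (2S,3S)-epoxy alcohol (1S,10S in germacrane numbering)
Conditions: L-fructose-derived Shi ketone (0.3 equiv), Oxone, K2CO3, Bu4NHSO4 (cat.), MeCN/dimethoxymethane/aq. borate–EDTA buffer, 0 °C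
Reagents that add atoms: potassium peroxymonosulfate (active salt of Oxone), [K+].[O-]S(=O)(=O)OO
Why: Shi epoxidation by the chiral dioxirane attacks only the electron-rich E-trisubstituted C1=C10 alkene, and the L-fructose-derived ketone should set C1 and C10 as (S,S) by reagent control.

**Step 15**
Reactants: 25 epoxy alcohol
Product: 26 β,γ-epoxy aldehyde
Conditions: DMP, pyridine, CH2Cl2, 0 °C; used at once
Reagents that add atoms: none
Why: Buffered Dess–Martin oxidation gives the β,γ-epoxy aldehyde without the base that would open the epoxide by enolisation.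

**Step 16**
Reactants: 26 β,γ-epoxy aldehyde
Product: 27 (1S,3RS,4Z,6S,7R,8S,10S)-6-(tert-butyldimethylsilyloxy)-1,10-epoxy-3-hydroxygermacra-4,11(13)-dien-12,8-olide
Conditions: CrCl2, NiCl2 (cat.), degassed DMSO, rt, high dilution (2 mM), slow addition
Reagents that add atoms: none
Why: In this Nozaki–Hiyama–Kishi macrocyclisation the nickel-activated Z-vinyl iodide is transferred to chromium and adds to the aldehyde with retention of alkene geometry under near-neutral conditions; the new C3 carbinol needs no control because it is oxidised next.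

**Step 17**
Reactants: 27 macrocyclic epoxy alcohol
Product: 30 (4Z,6S,7R,8S,10R)-6-(tert-butyldimethylsilyloxy)-3,10-epoxy-1-oxogermacra-2,4,11(13)-trien-12,8-olide, via epoxy enone 28 (not isolated), via hydroxydihydrofuran 29 (not isolated)
Conditions: DMP (3.5 equiv), CH2Cl2, 0 °C to rt; then CSA (0.1 equiv), rt, same flask
Reagents that add atoms: none
Why: DMP first oxidises the C3 allylic alcohol to the Z-enone 28, whose carbonyl oxygen attacks the acid-activated epoxide at the tertiary carbon C10 anti to the departing epoxide oxygen; the cyclic dienyl oxocarbenium ion then loses a proton from C2 to give the 3-hydroxy-2,3-dihydrofuran 29, which the remaining DMP oxidises at C1 to the 3(2H)-furanone. The closest known reaction type is the acid-catalysed cyclisation of β,γ-epoxy ketones to 3-hydroxy-2,3-dihydrofurans (furans where dehydration is possible), run here transannularly. The five-membered ring O–C3–C2–C1–C10 closes by a 5-endo epoxide opening, which turns the ten-membered carbocycle into the 11-oxabicyclo[6.2.1]undecane core. The only new stereocentre, C10, arises by inversion of the (10S) epoxide carbon set in the Shi step and should therefore be (10R), while C1 and C3 end as sp2 carbons. The step needs attack at C10 and not at C1, carbonyl participation ahead of 1,2-hydride shift or opening to the 10-hydroxy-1-en-3-one, and survival of the acid-labile intermediate 29. These are secured by the cation-stabilising tertiary C10 with the 1,3-placed enone oxygen (the 4-exo alternative is an oxetane), by acidic and not basic conditions, and by immediate oxidation in the same flask.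

**Step 18**
Reactants: 30 silyl-protected furanone
Product: 31 (4Z,6S,7S,8S,10R)-6-hydroxy-3,10-epoxy-1-oxogermacra-2,4,11(13)-trien-12,8-olide
Conditions: HF·pyridine, pyridine, THF, 0 °C to rt
Reagents that add atoms: none
Why: Buffered fluoride desilylation frees the C6 hydroxyl without base strong enough to harm the furanone or the α-methylene lactone.

**Step 19**
Reactants: 32 angelic acid
Product: 33 (Z)-2-methylbut-2-en-1-ol
Conditions: LiAlH4, Et2O, 0 °C
Reagents that add atoms: none
Why: Hydride reduction of the acid gives the allylic alcohol with the Z geometry retained.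

**Step 20**
Reactants: 33 (Z)-2-methylbut-2-en-1-ol
Product: 34 [(2S,3R)-2,3-dimethyloxiran-2-yl]methanol
Conditions: Ti(OiPr)4, L-(+)-diethyl tartrate, t-BuOOH, 4 Å molecular sieves, CH2Cl2, −20 °C
Reagents that add atoms: tert-butyl hydroperoxide, CC(C)(C)OO
Why: Sharpless asymmetric epoxidation with the L-(+)-tartrate delivers oxygen to the face that gives the (2S,3R) epoxy alcohol, the same facial sense as for nerol.

**Step 21**
Reactants: 34 epoxy alcohol
Product: 35 (2R,3R)-2,3-dimethyloxirane-2-carboxylic acid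
Conditions: RuCl3 (cat.), NaIO4, CCl4/MeCN/H2O, rt
Reagents that add atoms: sodium periodate, [Na+].[O-]I(=O)(=O)=O
Why: Catalytic ruthenium tetroxide oxidation converts 2,3-epoxy alcohols into glycidic acids without touching the epoxide or its stereocentres.

**Step 22**
Reactants: 31 C6 alcohol; 35 (2R,3R)-2,3-dimethyloxirane-2-carboxylic acid
Product: 37 CNP0258430.3, via mixed anhydride 36 (not isolated)
Conditions: 2,4,6-trichlorobenzoyl chloride, Et3N, toluene, rt; then 31, DMAP, toluene, rt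
Reagents that add atoms: none
Why: Yamaguchi esterification acylates the hindered secondary C6 hydroxyl through the mixed anhydride under mild base, and the epoxy acid has no α-hydrogen to epimerise.

**Compound list**

1 | 4-(tert-butyldimethylsilyloxy)but-1-yne | C#CCCO[Si](C)(C)C(C)(C)C | starting material
2 | ethylene oxide | C1CO1 | starting material
3 | [(E)-4-(tert-butyldimethylsilyloxy)-2-methylbut-1-en-1-yl]dimethylalane | C[Al](C)/C=C(\C)CCO[Si](C)(C)C(C)(C)C | intermediate
4 | lithium butyl[(E)-4-(tert-butyldimethylsilyloxy)-2-methylbut-1-en-1-yl]dimethylalanate | [Li+].CCCC[Al-](C)(C)/C=C(\C)CCO[Si](C)(C)C(C)(C)C | intermediate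
5 | (E)-6-(tert-butyldimethylsilyloxy)-4-methylhex-3-en-1-ol | OCC/C=C(\C)CCO[Si](C)(C)C(C)(C)C | intermediate
6 | tert-butyl{[(E)-6-(4-methoxybenzyloxy)-3-methylhex-3-en-1-yl]oxy}dimethylsilane | COc1ccc(COCC/C=C(\C)CCO[Si](C)(C)C(C)(C)C)cc1 | intermediate
7 | (E)-6-(4-methoxybenzyloxy)-3-methylhex-3-en-1-ol | COc1ccc(COCC/C=C(\C)CCO)cc1 | intermediate
8 | (E)-6-(4-methoxybenzyloxy)-3-methylhex-3-enal | COc1ccc(COCC/C=C(\C)CC=O)cc1 | intermediate
9 | (R)-4-benzyloxazolidin-2-one | O=C1N[C@H](Cc2ccccc2)CO1 | starting material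
10 | methyl 4-chloro-4-oxobutanoate | COC(=O)CCC(Cl)=O | starting material
11 | methyl 4-[(R)-4-benzyl-2-oxooxazolidin-3-yl]-4-oxobutanoate | COC(=O)CCC(=O)N1[C@H](Cc2ccccc2)COC1=O | intermediate
12 | methyl (3R,4S,6E)-3-[(R)-4-benzyl-2-oxooxazolidine-3-carbonyl]-4-hydroxy-9-(4-methoxybenzyloxy)-6-methylnon-6-enoate | COC(=O)C[C@H]([C@@H](O)C/C(C)=C/CCOCc1ccc(OC)cc1)C(=O)N2[C@H](Cc3ccccc3)COC2=O | intermediate
13 | (R)-4-benzyl-3-{(2S,3R)-2-[(E)-5-(4-methoxybenzyloxy)-2-methylpent-2-en-1-yl]-5-oxooxolane-3-carbonyl}oxazolidin-2-one | O=C1C[C@@H](C(=O)N2[C@H](Cc3ccccc3)COC2=O)[C@H](C/C(C)=C/CCOCc4ccc(OC)cc4)O1 | intermediate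
14 | (2S,3R)-2-[(E)-5-(4-methoxybenzyloxy)-2-methylpent-2-en-1-yl]-5-oxooxolane-3-carboxylic acid | O=C1C[C@@H](C(=O)O)[C@H](C/C(C)=C/CCOCc2ccc(OC)cc2)O1 | intermediate
15 | tributyl(prop-1-yn-1-yl)stannane | CC#C[Sn](CCCC)(CCCC)CCCC | starting material
16 | (2S,3R)-2-[(E)-5-(4-methoxybenzyloxy)-2-methylpent-2-en-1-yl]-5-oxooxolane-3-carbonyl chloride | O=C1C[C@@H](C(Cl)=O)[C@H](C/C(C)=C/CCOCc2ccc(OC)cc2)O1 | intermediate
17 | (4R,5S)-4-(but-2-ynoyl)-5-[(E)-5-(4-methoxybenzyloxy)-2-methylpent-2-en-1-yl]oxolan-2-one | O=C1C[C@@H](C(=O)C#CC)[C@H](C/C(C)=C/CCOCc2ccc(OC)cc2)O1 | intermediate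
18 | (4R,5S)-4-[(Z)-3-iodobut-2-enoyl]-5-[(E)-5-(4-methoxybenzyloxy)-2-methylpent-2-en-1-yl]oxolan-2-one | O=C1C[C@@H](C(=O)/C=C(/C)I)[C@H](C/C(C)=C/CCOCc2ccc(OC)cc2)O1 | intermediate
19 | (4S,5S)-4-[(1R,2Z)-1-hydroxy-3-iodobut-2-en-1-yl]-5-[(E)-5-(4-methoxybenzyloxy)-2-methylpent-2-en-1-yl]oxolan-2-one | O=C1C[C@@H]([C@@H](O)/C=C(/C)I)[C@H](C/C(C)=C/CCOCc2ccc(OC)cc2)O1 | intermediate
20 | (4R,5S)-4-[(1R,2Z)-1-(tert-butyldimethylsilyloxy)-3-iodobut-2-en-1-yl]-5-[(E)-5-(4-methoxybenzyloxy)-2-methylpent-2-en-1-yl]oxolan-2-one | O=C1C[C@@H]([C@@H](O[Si](C)(C)C(C)(C)C)/C=C(/C)I)[C@H](C/C(C)=C/CCOCc2ccc(OC)cc2)O1 | intermediate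
21 | 3-[(dimethylamino)methyl] derivative of 20 (lactone C3 epimers) | O=C1C(CN(C)C)[C@@H]([C@@H](O[Si](C)(C)C(C)(C)C)/C=C(/C)I)[C@H](C/C(C)=C/CCOCc2ccc(OC)cc2)O1 | intermediate
22 | 3-[(trimethylammonio)methyl] iodide derived from 21 | O=C1C(C[N+](C)(C)C)[C@@H]([C@@H](O[Si](C)(C)C(C)(C)C)/C=C(/C)I)[C@H](C/C(C)=C/CCOCc2ccc(OC)cc2)O1.[I-] | intermediate
23 | (4R,5S)-4-[(1R,2Z)-1-(tert-butyldimethylsilyloxy)-3-iodobut-2-en-1-yl]-5-[(E)-5-(4-methoxybenzyloxy)-2-methylpent-2-en-1-yl]-3-methylideneoxolan-2-one | O=C1C(=C)[C@@H]([C@@H](O[Si](C)(C)C(C)(C)C)/C=C(/C)I)[C@H](C/C(C)=C/CCOCc2ccc(OC)cc2)O1 | intermediate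
24 | (4R,5S)-4-[(1R,2Z)-1-(tert-butyldimethylsilyloxy)-3-iodobut-2-en-1-yl]-5-[(E)-5-hydroxy-2-methylpent-2-en-1-yl]-3-methylideneoxolan-2-one | O=C1C(=C)[C@@H]([C@@H](O[Si](C)(C)C(C)(C)C)/C=C(/C)I)[C@H](C/C(C)=C/CCO)O1 | intermediate
25 | (4R,5S)-4-[(1R,2Z)-1-(tert-butyldimethylsilyloxy)-3-iodobut-2-en-1-yl]-5-{[(2S,3S)-3-(2-hydroxyethyl)-2-methyloxiran-2-yl]methyl}-3-methylideneoxolan-2-one | O=C1C(=C)[C@@H]([C@@H](O[Si](C)(C)C(C)(C)C)/C=C(/C)I)[C@H](C[C@]2(C)O[C@H]2CCO)O1 | intermediate
26 | (4R,5S)-4-[(1R,2Z)-1-(tert-butyldimethylsilyloxy)-3-iodobut-2-en-1-yl]-5-{[(2S,3S)-2-methyl-3-(2-oxoethyl)oxiran-2-yl]methyl}-3-methylideneoxolan-2-one | O=C1C(=C)[C@@H]([C@@H](O[Si](C)(C)C(C)(C)C)/C=C(/C)I)[C@H](C[C@]2(C)O[C@H]2CC=O)O1 | intermediate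
27 | (1S,3RS,4Z,6S,7R,8S,10S)-6-(tert-butyldimethylsilyloxy)-1,10-epoxy-3-hydroxygermacra-4,11(13)-dien-12,8-olide | C=C1C(=O)O[C@H]2C[C@]3(C)O[C@H]3CC(O)/C(C)=C\[C@H](O[Si](C)(C)C(C)(C)C)[C@H]12 | intermediate
28 | (1S,4Z,6S,7R,8S,10S)-6-(tert-butyldimethylsilyloxy)-1,10-epoxy-3-oxogermacra-4,11(13)-dien-12,8-olide | C=C1C(=O)O[C@H]2C[C@]3(C)O[C@H]3CC(=O)/C(C)=C\[C@H](O[Si](C)(C)C(C)(C)C)[C@H]12 | intermediate
29 | (1S,4Z,6S,7R,8S,10R)-6-(tert-butyldimethylsilyloxy)-3,10-epoxy-1-hydroxygermacra-2,4,11(13)-trien-12,8-olide | C=C1C(=O)O[C@H]2C[C@@]3(C)OC(=C[C@@H]3O)/C(C)=C\[C@H](O[Si](C)(C)C(C)(C)C)[C@H]12 | intermediate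
30 | (4Z,6S,7R,8S,10R)-6-(tert-butyldimethylsilyloxy)-3,10-epoxy-1-oxogermacra-2,4,11(13)-trien-12,8-olide | C=C1C(=O)O[C@H]2C[C@@]3(C)OC(=CC3=O)/C(C)=C\[C@H](O[Si](C)(C)C(C)(C)C)[C@H]12 | intermediate
31 | (4Z,6S,7S,8S,10R)-6-hydroxy-3,10-epoxy-1-oxogermacra-2,4,11(13)-trien-12,8-olide | C=C1C(=O)O[C@H]2C[C@@]3(C)OC(=CC3=O)/C(C)=C\[C@H](O)[C@H]12 | intermediate
32 | angelic acid, (Z)-2-methylbut-2-enoic acid | C/C=C(/C)C(=O)O | starting material
33 | (Z)-2-methylbut-2-en-1-ol | C/C=C(/C)CO | intermediate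
34 | [(2S,3R)-2,3-dimethyloxiran-2-yl]methanol | OC[C@]1(C)O[C@@H]1C | intermediate
35 | (2R,3R)-2,3-dimethyloxirane-2-carboxylic acid | OC(=O)[C@]1(C)O[C@@H]1C | intermediate
36 | (2R,3R)-2,3-dimethyloxirane-2-carboxylic 2,4,6-trichlorobenzoic anhydride | O=C(OC(=O)[C@]1(C)O[C@@H]1C)c2c(Cl)cc(Cl)cc2Cl | intermediate
37 | CNP0258430.3, (4Z,6S,7R,8S,10R)-6-[(2R,3R)-2,3-dimethyloxirane-2-carbonyloxy]-3,10-epoxy-1-oxogermacra-2,4,11(13)-trien-12,8-olide | C=C1C(=O)O[C@H]2C[C@@]3(C)OC(=CC3=O)/C(C)=C\[C@H](OC(=O)[C@]3(C)O[C@@H]3C)[C@H]12 | target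

**Step count and risks**

Total: 22 steps. Longest linear sequence: 18 steps (steps 1–4, 6–18 and 22).

Most likely to fail, in this order:

Step 17. Before the carbonyl oxygen engages C10, the β,γ-epoxy enone may open by enolisation towards C2 to the 10-hydroxy-1-en-3-one, or undergo a 1,2-hydride shift; the hydroxydihydrofuran may also ionise at C1 under acid. Fallback: setting out from 27, the C3 hydroxyl is used as the nucleophile in place of the ketone. CSA (cat.) in CH2Cl2 should open the epoxide at C10 in the same 5-endo sense, with inversion, to give (1S,3RS,4Z,6S,7R,8S,10R)-6-(tert-butyldimethylsilyloxy)-3,10-epoxy-1-hydroxygermacra-4,11(13)-dien-12,8-olide F1. Dess–Martin oxidation then gives the tetrahydrofuran-3-one (3RS,4Z,6S,7R,8S,10R)-6-(tert-butyldimethylsilyloxy)-3,10-epoxy-1-oxogermacra-4,11(13)-dien-12,8-olide F2. Dehydrogenation across C2–C3 with IBX in DMSO at 65 °C returns to the route at 30.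

Step 16. Ring closure may lose out to oligomerisation, and the β,γ-epoxy aldehyde may be consumed by enolisation and epoxide opening before the C–C bond forms. Fallback: setting out from 24, the order of epoxidation and ring closure is reversed. Buffered Dess–Martin oxidation gives the β,γ-unsaturated aldehyde (4R,5S)-4-[(1R,2Z)-1-(tert-butyldimethylsilyloxy)-3-iodobut-2-en-1-yl]-5-[(E)-2-methyl-5-oxopent-2-en-1-yl]-3-methylideneoxolan-2-one F3. The same CrCl2/NiCl2 closure gives the macrocyclic dienol (1(10)E,3RS,4Z,6S,7R,8S)-6-(tert-butyldimethylsilyloxy)-3-hydroxygermacra-1(10),4,11(13)-trien-12,8-olide F4. Epoxidation of its more electron-rich C1=C10 alkene with the L-fructose-derived Shi ketone returns to the route at 27.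

Step 10. Facial selectivity may be poor if the C7 stereocentre opposes the catalyst or if the lactone-bearing flank, not the iodoalkenyl group, behaves as the large substituent. Fallback: setting out from 18, Luche reduction (NaBH4, CeCl3, MeOH, −78 °C) is run under substrate control. Should the C6 epimer (4S,5S)-4-[(1S,2Z)-1-hydroxy-3-iodobut-2-en-1-yl]-5-[(E)-5-(4-methoxybenzyloxy)-2-methylpent-2-en-1-yl]oxolan-2-one F5 predominate, a Mitsunobu reaction with chloroacetic acid (PPh3, DIAD, THF) inverts C6 to the chloroacetate (4R,5S)-4-[(1R,2Z)-1-(chloroacetoxy)-3-iodobut-2-en-1-yl]-5-[(E)-5-(4-methoxybenzyloxy)-2-methylpent-2-en-1-yl]oxolan-2-one F6. Thiourea with NaHCO3 in EtOH removes the chloroacetyl group and returns to the route at 19.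

**Further compounds**

F1 | step 17 | (1S,3RS,4Z,6S,7R,8S,10R)-6-(tert-butyldimethylsilyloxy)-3,10-epoxy-1-hydroxygermacra-4,11(13)-dien-12,8-olide | C=C1C(=O)O[C@H]2C[C@@]3(C)OC(C[C@@H]3O)/C(C)=C\[C@H](O[Si](C)(C)C(C)(C)C)[C@H]12
F2 | step 17 | (3RS,4Z,6S,7R,8S,10R)-6-(tert-butyldimethylsilyloxy)-3,10-epoxy-1-oxogermacra-4,11(13)-dien-12,8-olide | C=C1C(=O)O[C@H]2C[C@@]3(C)OC(CC3=O)/C(C)=C\[C@H](O[Si](C)(C)C(C)(C)C)[C@H]12
F3 | step 16 | (4R,5S)-4-[(1R,2Z)-1-(tert-butyldimethylsilyloxy)-3-iodobut-2-en-1-yl]-5-[(E)-2-methyl-5-oxopent-2-en-1-yl]-3-methylideneoxolan-2-one | O=C1C(=C)[C@@H]([C@@H](O[Si](C)(C)C(C)(C)C)/C=C(/C)I)[C@H](C/C(C)=C/CC=O)O1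
F4 | step 16 | (1(10)E,3RS,4Z,6S,7R,8S)-6-(tert-butyldimethylsilyloxy)-3-hydroxygermacra-1(10),4,11(13)-trien-12,8-olide | C=C1C(=O)O[C@H]2C/C(C)=C/CC(O)/C(C)=C\[C@H](O[Si](C)(C)C(C)(C)C)[C@H]12
F5 | step 10 | (4S,5S)-4-[(1S,2Z)-1-hydroxy-3-iodobut-2-en-1-yl]-5-[(E)-5-(4-methoxybenzyloxy)-2-methylpent-2-en-1-yl]oxolan-2-one | O=C1C[C@@H]([C@H](O)/C=C(/C)I)[C@H](C/C(C)=C/CCOCc2ccc(OC)cc2)O1
F6 | step 10 | (4R,5S)-4-[(1R,2Z)-1-(chloroacetoxy)-3-iodobut-2-en-1-yl]-5-[(E)-5-(4-methoxybenzyloxy)-2-methylpent-2-en-1-yl]oxolan-2-one | O=C1C[C@@H]([C@@H](OC(=O)CCl)/C=C(/C)I)[C@H](C/C(C)=C/CCOCc2ccc(OC)cc2)O1
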